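**Assumption:** both building blocks are bought as catalogue compounds, and the enantiomer of the acid of step 2 is chosen to give the (4S) centre.

## Retrosynthetic overview

1. The target (cis, 1S,4S) ⇐ (4S)-4-aryl-5-methoxy-1-tetralone, by a catalyst-controlled ketone reduction that sets C1.
2. The 4-aryl tetralone ⇐ 8-methoxy-1-naphthol (attacking through C4, para to OH) + the C4 benzylic cation of 4-hydroxy-5-methoxy-1-tetralone. This is the presumed biogenetic dehydrative Friedel–Crafts union, run under a confined chiral acid so that the C4–C1′ bond and the C4 stereocentre form in one event.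
3. 4-Hydroxy-5-methoxy-1-tetralone ⇐ 5-methoxy-1-tetralone, by benzylic bromination and hydrolysis.
4. Ring order: no ring is built. The tetralone bicycle and the naphthalene bicycle are bought intact, as in the biogenesis, where two preformed naphthalene-derived units are joined by one C–C bond.

## Route

Step 1
Reactants: 1 5-methoxy-1-tetralone (5-methoxy-3,4-dihydronaphthalen-1(2H)-one)
Product: 3 rac-4-hydroxy-5-methoxy-3,4-dihydronaphthalen-1(2H)-one, via rac-4-bromo-5-methoxy-1-tetralone 2 (not isolated)
Conditions: N-bromosuccinimide (1.05 equiv), 2,2′-azobis(2-methylpropionitrile) (5 mol%), PhCF3, 80 °C, hν; filter, evaporate; then Ag2CO3 (0.6 equiv), acetone/H2O 4:1, 20 °C, dark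
Reagents that add atoms: water (O); N-bromosuccinimide (O=C1CCC(=O)N1Br) puts bromine into 2 only, none of it stays in 3
Why: Wohl–Ziegler radical bromination takes the C4–H, the only benzylic C–H (further weakened by the ortho-methoxy group), and the ortho-methoxybenzylic bromide is hydrolysed at once by silver-assisted SN1 substitution; C4 is formed racemic, which does not matter because it is ionised in step 2.

Step 2
Reactants: 3 rac-4-hydroxy-5-methoxy-3,4-dihydronaphthalen-1(2H)-one; 4 8-methoxynaphthalen-1-ol (2 equiv, excess recovered)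
Product: 6 (4S)-4-(4-hydroxy-5-methoxynaphthalen-1-yl)-5-methoxy-3,4-dihydronaphthalen-1(2H)-one, via 5-methoxy-1-oxotetralin-4-ylium cation 5 (not isolated)
Conditions: IDPi acid HN[P(=NSO2CF3)(O2C20H10Ar2)]2, Ar = 3,5-(CF3)2C6H3, each O2C20H10Ar2 a 3,3′-diaryl-1,1′-binaphthalene-2,2′-diolate of the same configuration (5 mol%, used as whichever enantiomer delivers (4S)-6), 5 Å molecular sieves, CH2Cl2/toluene, −40 → −20 °C, slow addition of 3
Reagents that add atoms: none
Why: Proposed new method: the strong confined acid ionises the ortho-methoxybenzylic alcohol 3 with loss of water to the achiral cation 5, held as a contact ion pair inside the aryl-walled pocket of the chiral anion, and C4 of naphthol 4 (para to OH, the site used in nature; the OH is tied up by its hydrogen bond to the peri-methoxy group) attacks one face to set C4 as (S) in an enantioconvergent counteranion-directed SN1 Friedel–Crafts alkylation; the closest known reaction types are confined imidodiphosphorimidate-catalysed asymmetric SN1 substitutions of racemic secondary benzylic electrophiles and chiral phosphoric acid-catalysed additions of naphthols to ortho-quinone methides generated from benzylic alcohols.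

Step 3
Reactants: 6 (4S)-4-(4-hydroxy-5-methoxynaphthalen-1-yl)-5-methoxy-3,4-dihydronaphthalen-1(2H)-one
Product: 7 (1S,4S)-4-(4-hydroxy-5-methoxynaphthalen-1-yl)-5-methoxy-1,2,3,4-tetrahydronaphthalen-1-ol (cis)
Conditions: RuCl[(S,S)-TsDPEN](p-cymene) (1 mol%), HCO2H/Et3N 5:2, EtOAc, 30 °C; chromatography
Reagents that add atoms: none
Why: Noyori–Ikariya asymmetric transfer hydrogenation with the (S,S) catalyst delivers hydride to the face that gives the (1S) carbinol, as it does for 1-tetralone itself, and on the (4S) ketone this is also the face anti to the pseudoaxial C4 aryl group, so catalyst and substrate preferences match to give the cis-(1S,4S) product; any (4R) ketone carried through becomes the separable trans-(1S,4R) diastereomer, so the step also raises the ee of 7, and the free naphthol is tolerated.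

## Compound list

1 | 5-methoxy-1-tetralone (5-methoxy-3,4-dihydronaphthalen-1(2H)-one) | COc1cccc2c1CCCC2=O | starting material
2 | rac-4-bromo-5-methoxy-3,4-dihydronaphthalen-1(2H)-one | COc1cccc2c1C(Br)CCC2=O | intermediate
3 | rac-4-hydroxy-5-methoxy-3,4-dihydronaphthalen-1(2H)-one | COc1cccc2c1C(O)CCC2=O | intermediate
4 | 8-methoxynaphthalen-1-ol | COc1cccc2cccc(O)c12 | starting material
5 | 5-methoxy-1-oxo-1,2,3,4-tetrahydronaphthalen-4-ylium (ion pair with the chiral acid anion) | COc1cccc2c1[CH+]CCC2=O | intermediate
6 | (4S)-4-(4-hydroxy-5-methoxynaphthalen-1-yl)-5-methoxy-3,4-dihydronaphthalen-1(2H)-one | COc1cccc2c1[C@H](c1ccc(O)c3c(OC)cccc13)CCC2=O | intermediate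
7 | (1S,4S)-4-(4-hydroxy-5-methoxynaphthalen-1-yl)-5-methoxy-1,2,3,4-tetrahydronaphthalen-1-ol | COc1cccc2c1[C@H](c1ccc(O)c3c(OC)cccc13)CC[C@@H]2O | target

## Step count and risks

Total steps: 3. Longest linear sequence: 3 (1 → 3 → 6 → 7); 4 enters in step 2.

**Most likely to fail, in order:**

**Step 2.** The risks are low enantioselectivity, competing attack through C2 of the naphthol, and E1 loss of the cation to 5-methoxy-1-naphthol. Fallback, setting out from 3 and 4: the two are joined with no chiral information, in hexafluoroisopropanol with 5 mol% TfOH at 0 °C (plain SN1 Friedel–Crafts), to give the racemic ketone rac-4-(4-hydroxy-5-methoxynaphthalen-1-yl)-5-methoxy-3,4-dihydronaphthalen-1(2H)-one F1. F1 is then reduced with the ruthenium catalyst of step 3, which turns the two enantiomers into diastereomers. The (4S) half gives 7 and the (4R) half gives the trans diol (1S,4R)-4-(4-hydroxy-5-methoxynaphthalen-1-yl)-5-methoxy-1,2,3,4-tetrahydronaphthalen-1-ol F2, removed by chromatography. The route is rejoined at 7, at the price of a 50% ceiling.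

**Step 1.** The risks are bromination on the ring or at C2, and elimination of 2 to 5-methoxy-1-naphthol during hydrolysis. Fallback, setting out from 1: the C4–H is acyloxylated directly by a Kharasch–Sosnovsky reaction (tert-butyl perbenzoate, CuBr 5 mol%, MeCN, 70 °C). The electrophilic tert-butoxyl radical abstracts the electron-rich benzylic hydrogen rather than the one next to the carbonyl, giving rac-8-methoxy-4-oxo-1,2,3,4-tetrahydronaphthalen-1-yl benzoate F3. Methanolysis (K2CO3, MeOH, 0 °C) frees the alcohol, and the route is rejoined at 3.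

**Step 3.** The risks are interference of the free peri-methoxy naphthol with the ruthenium catalyst, or insufficient catalyst control over the remote C4 centre. Fallback, setting out from 6: the naphthol is capped (TBSCl, imidazole, DMF, 20 °C) to give the silyl ether (4S)-4-[4-(tert-butyldimethylsilyloxy)-5-methoxynaphthalen-1-yl]-5-methoxy-3,4-dihydronaphthalen-1(2H)-one F4. The ketone is then reduced by a Corey–Bakshi–Shibata reduction ((R)-1-methyl-3,3-diphenyltetrahydro-1H,3H-pyrrolo[1,2-c][1,3,2]oxazaborole 10 mol%, BH3·SMe2, THF, −20 °C), which gives (S)-1-tetralols, to the carbinol (1S,4S)-4-[4-(tert-butyldimethylsilyloxy)-5-methoxynaphthalen-1-yl]-5-methoxy-1,2,3,4-tetrahydronaphthalen-1-ol F5. Bu4NF in THF at 0 °C removes the silyl group, and the route is rejoined at 7.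

## Further compounds

F1 | step 2 | rac-4-(4-hydroxy-5-methoxynaphthalen-1-yl)-5-methoxy-3,4-dihydronaphthalen-1(2H)-one | COc1cccc2c1C(c1ccc(O)c3c(OC)cccc13)CCC2=O
F2 | step 2 | (1S,4R)-4-(4-hydroxy-5-methoxynaphthalen-1-yl)-5-methoxy-1,2,3,4-tetrahydronaphthalen-1-ol (trans) | COc1cccc2c1[C@@H](c1ccc(O)c3c(OC)cccc13)CC[C@@H]2O
F3 | step 1 | rac-8-methoxy-4-oxo-1,2,3,4-tetrahydronaphthalen-1-yl benzoate | COc1cccc2c1C(OC(=O)c1ccccc1)CCC2=O
F4 | step 3 | (4S)-4-[4-(tert-butyldimethylsilyloxy)-5-methoxynaphthalen-1-yl]-5-methoxy-3,4-dihydronaphthalen-1(2H)-one | COc1cccc2c1[C@H](c1ccc(O[Si](C)(C)C(C)(C)C)c3c(OC)cccc13)CCC2=O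
F5 | step 3 | (1S,4S)-4-[4-(tert-butyldimethylsilyloxy)-5-methoxynaphthalen-1-yl]-5-methoxy-1,2,3,4-tetrahydronaphthalen-1-ol | COc1cccc2c1[C@H](c1ccc(O[Si](C)(C)C(C)(C)C)c3c(OC)cccc13)CC[C@@H]2O
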